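With the rate constants unknown, choose the next partner dose from the two earlier runs, working in decades of dose.

common to all: left-handed substrate 0.10 M; right-handed substrate 0.10 M; free catalyst 0.76 mM

| run | partner | remark | time |
|---|---|---|---|
| violet | 0.030 M (fed, over 50 s) | run made earlier; the fed solution adds 0.20 times the starting volume |  |
| grey | 0.12 M (fed, over 50 s) | run made earlier; the fed solution adds 0.20 times the starting volume |  |
| flask | 0.0600 M (fed, over 50 s) | the fed solution adds 0.20 times the starting volume | 3.0 min |

| run | time / min | left-handed substrate / % | right-handed substrate / % |
|---|---|---|---|
| violet | 0.200 | 49.8 | 49.9 |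
| violet | 0.417 | 48.8 | 50.5 |
| violet | 1.00 | 44.7 | 50.4 |
| violet | 2.50 | 41.8 | 50.1 |
| grey | 0.200 | 48.8 | 49.9 |
| grey | 0.417 | 44.6 | 50.1 |
| grey | 1.00 | 34.8 | 50.3 |
| grey | 2.50 | 27.1 | 50.0 |

(scatter of a reading: 0.3 percentage points)

- part of the left-handed substrate and right-handed substrate charged together that has reacted at 3.0 min
- excess of left-handed product over right-handed product in the product at 3.0 min
- excess of right-handed substrate over left-handed substrate among what is left of the two at 3.0 min

- free catalyst is single-handed; left-handed substrate and right-handed substrate are mirror images of each other, charged as a racemate, each of them at the stated concentration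
- every charge counts on the volume at the start, and the solution that is fed holds the whole dose
- steps thought possible: partner + free catalyst + left-handed substrate -> free catalyst + left-handed product; partner + free catalyst + right-handed substrate -> free catalyst + right-handed product; 2 free catalyst <-> resting dimer; 2 partner -> homo dimer; free catalyst -> spent catalyst
- an excess is below zero if the other one leads

Read the loss of left-handed substrate at 2.50 min, in percent of both substrates together: the violet run has lost 8.20% and the grey run 22.9%. The right-handed substrate in the grey run reads 50.0%, so take c as that loss. Call n = 0.741 the dose order, the decades of loss gained per decade of partner dose. It lies below one, so the grey run gets less loss per unit of partner than the violet run. For 0.0600 M at 2.50 min, n gives a loss of 13.7%, so the grey dose takes 2.00 times that partner for 1.67 times that loss. So charge 0.0600 M, leave the substrates, catalyst and feed as they were, and read at 3.0 min. This dose stands 0.301 decades above the violet dose. Commit to 13.7% as a lower mark for c, which puts eS at 15.9% or above.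

The forecast gives 14.4% for c, 99% for eP and 16.8% for eS. It stands 0.7 percentage points above this mark for the time up to 3.0 min, noting that “The late rate is decaying”.

The flask gives 14.9% for c, 98.4% for eP and 17.2% for eS, so c lies 1.2 points above the mark and the forecast holds.

    partner + free catalyst + left-handed substrate → free catalyst + left-handed product (k = 815 L² mol⁻² s⁻¹)
    partner + free catalyst + right-handed substrate → free catalyst + right-handed product (k = 5.45 L² mol⁻² s⁻¹)
    2 free catalyst ⇌ resting dimer, settled at all times (K = 4100 L mol⁻¹)
    2 partner → homo dimer (k = 0.0967 L mol⁻¹ s⁻¹)
    free catalyst → spent catalyst (k = 0.0284 s⁻¹)

The power rule behind the forecast breaks in the neighbour charged with 0.24 M of partner. Carrying n from the flask's c puts that neighbour at 41.6%, but it reaches 33.3%, a local order of 0.581, less than n. In the flask the reaction of free catalyst to spent catalyst holds c down: with that step taken away, c stands at 20.3% against 14.9%, a gain of 5.4 points.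

(The data were generated by integration for substances that don't exist; scatter was added.)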